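**Retrosynthetic overview**
- Target ⇐ global desilylation of a bis-silyl ether; the exocyclic C7=C8 alkene ⇐ intermolecular aldol addition (C7–C8 bond) of the lithium dienolate of a 2-bromo-4-silyloxycyclopentenone (ring plus lower chain) to a γ-silyloxy enal (upper chain), then mesylate elimination.
- Bromoenone ⇐ enone by nucleophilic epoxidation, bromide opening and dehydration; enone ⇐ anti-selective 1,2-propargylation of enantiopure 4-silyloxycyclopentenone, skipped-diyne coupling, Lindlar reduction, desilylation and allylic oxidation (chirality relayed from C9 to C12).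
- Enal ⇐ cross-metathesis of an (S)-allylic silyl ether with crotonaldehyde; the C4 centre ⇐ asymmetric transfer hydrogenation of an ynone made from methyl succinyl chloride and bis(trimethylsilyl)acetylene.
- Rings: the single carbocycle is bought intact as the cyclopentenone; no ring is formed in the route.

Assumption: the enantiopure prostaglandin building block used as compound 1 is taken as a purchasable starting material, and aqueous quenches are treated as work-up. Prostanoid numbering (C1 ester carbon to C20) is used for the late compounds.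

**Step 1**
Reactants: 1 (R)-4-(tert-butyldimethylsilyloxy)cyclopent-2-en-1-one; 2 propargyl bromide
Product: 4 (1S,4R)-4-(tert-butyldimethylsilyloxy)-1-(prop-2-yn-1-yl)cyclopent-2-en-1-ol, via allenylzinc bromide 3 (not isolated)
Conditions: Zn dust (activated), THF, 0 °C; then 1, −40 → 0 °C; aq. NH4Cl
Reagents that add atoms: none
Why: Barbier-type carbonyl propargylation in which the allenylzinc adds 1,2 (SE2′) to the enone carbonyl anti to OTBS, so the new tertiary carbinol (future C12) has OH cis to OTBS; the minor diastereomer is removed by chromatography, which secures the enantiopurity of this centre.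

**Step 2**
Reactants: 4 (1S,4R)-4-(tert-butyldimethylsilyloxy)-1-(prop-2-yn-1-yl)cyclopent-2-en-1-ol; 5 1-bromopent-2-yne
Product: 8 (1S,4R)-4-(tert-butyldimethylsilyloxy)-1-(octa-2,5-diyn-1-yl)cyclopent-2-en-1-ol, via 1-iodopent-2-yne 6 (not isolated), via copper acetylide 7 (not isolated)
Conditions: CuI (1 equiv), NaI (1 equiv), K2CO3 (1.5 equiv), DMF, rt
Reagents that add atoms: none
Why: copper-mediated sp–sp3 coupling of a terminal alkyne with a propargylic halide (activated by in situ Finkelstein exchange) builds the skipped 1,4-diyne under carbonate conditions that tolerate the free tertiary alcohol and the silyl ether.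

**Step 3**
Reactants: 8 (1S,4R)-4-(tert-butyldimethylsilyloxy)-1-(octa-2,5-diyn-1-yl)cyclopent-2-en-1-ol
Product: 9 (1S,4R)-4-(tert-butyldimethylsilyloxy)-1-[(2Z,5Z)-octa-2,5-dien-1-yl]cyclopent-2-en-1-ol
Conditions: H2 (1 atm), Pd/CaCO3 poisoned with Pb(OAc)2 (Lindlar catalyst), quinoline, EtOAc, rt, stopped at 2 equiv H2
Reagents that add atoms: none
Why: Lindlar semi-hydrogenation adds H2 syn to each alkyne to give the (Z,Z)-skipped diene, while the poisoned catalyst leaves the ring alkene alone.

**Step 4**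
Reactants: 9 (1S,4R)-4-(tert-butyldimethylsilyloxy)-1-[(2Z,5Z)-octa-2,5-dien-1-yl]cyclopent-2-en-1-ol
Product: 10 (1S,4R)-1-[(2Z,5Z)-octa-2,5-dien-1-yl]cyclopent-2-ene-1,4-diol
Conditions: Bu4NF, THF, 0 °C → rt
Reagents that add atoms: none
Why: fluoride-induced desilylation frees the secondary allylic alcohol without touching a stereocentre (any residual diastereomer from step 1 is easily removed at this diol stage).

**Step 5**
Reactants: 10 (1S,4R)-1-[(2Z,5Z)-octa-2,5-dien-1-yl]cyclopent-2-ene-1,4-diol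
Product: 11 (S)-4-hydroxy-4-[(2Z,5Z)-octa-2,5-dien-1-yl]cyclopent-2-en-1-one
Conditions: activated MnO2 (excess), CH2Cl2, rt
Reagents that add atoms: none
Why: chemoselective allylic oxidation converts only the secondary allylic alcohol into the enone (the tertiary alcohol cannot be oxidised), leaving the quaternary carbinol as the sole stereocentre.

**Step 6**
Reactants: 11 (S)-4-hydroxy-4-[(2Z,5Z)-octa-2,5-dien-1-yl]cyclopent-2-en-1-one
Product: 12 (S)-4-[(2Z,5Z)-octa-2,5-dien-1-yl]-4-(triethylsilyloxy)cyclopent-2-en-1-one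
Conditions: Et3SiOTf, 2,6-lutidine, CH2Cl2, −78 °C
Reagents that add atoms: triethylsilyl trifluoromethanesulfonate, CC[Si](CC)(CC)OS(=O)(=O)C(F)(F)F
Why: silyl triflate protection of the hindered tertiary alcohol blocks the retro-aldol ring opening that would racemise this centre in the later basic steps.

**Step 7**
Reactants: 12 (S)-4-[(2Z,5Z)-octa-2,5-dien-1-yl]-4-(triethylsilyloxy)cyclopent-2-en-1-one
Product: 13 2,3-epoxy-4-[(2Z,5Z)-octa-2,5-dien-1-yl]-4-(triethylsilyloxy)cyclopentan-1-one (epoxide oxygen trans to OTES, quaternary centre as in 12)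
Conditions: 30% aq. H2O2, NaOH (cat.), MeOH, 0 °C
Reagents that add atoms: hydrogen peroxide, OO
Why: Weitz–Scheffer nucleophilic epoxidation attacks only the electron-poor enone alkene and not the isolated Z-alkenes; hydroperoxide is expected to add mainly anti to OTES, and either epoxide diastereomer converges in step 9.

**Step 8**
Reactants: 13 2,3-epoxy-4-[(2Z,5Z)-octa-2,5-dien-1-yl]-4-(triethylsilyloxy)cyclopentan-1-one
Product: 14 2-bromo-3-hydroxy-4-[(2Z,5Z)-octa-2,5-dien-1-yl]-4-(triethylsilyloxy)cyclopentan-1-one (Br trans to OH, OH trans to OTES)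
Conditions: LiBr, AcOH, THF, 0 °C → rt
Reagents that add atoms: lithium bromide, [Li+].[Br-]
Why: acid-assisted SN2 opening of the α,β-epoxy ketone by bromide at the carbonyl-activated, less hindered C2 (inversion) gives the trans-bromohydrin under conditions too mild to affect the skipped diene or the silyl ether.

**Step 9**
Reactants: 14 2-bromo-3-hydroxy-4-[(2Z,5Z)-octa-2,5-dien-1-yl]-4-(triethylsilyloxy)cyclopentan-1-one
Product: 16 (S)-2-bromo-4-[(2Z,5Z)-octa-2,5-dien-1-yl]-4-(triethylsilyloxy)cyclopent-2-en-1-one, via mesylate 15 (not isolated)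
Conditions: MsCl, Et3N, CH2Cl2, 0 °C → rt
Reagents that add atoms: none
Why: mesylation of the β-hydroxyl and E1cB elimination (the C2–H is acidified by the carbonyl and by bromine) give the 2-bromoenone and erase both temporary stereocentres.

**Step 10**
Reactants: 17 methyl 4-chloro-4-oxobutanoate; 18 bis(trimethylsilyl)acetylene
Product: 19 methyl 4-oxo-6-(trimethylsilyl)hex-5-ynoate
Conditions: AlCl3, CH2Cl2, 0 °C
Reagents that add atoms: none
Why: Friedel–Crafts-type acylation (ipso-substitution) of the alkynylsilane by the acid chloride gives the silyl ynone, the deactivated product resisting a second acylation.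

**Step 11**
Reactants: 19 methyl 4-oxo-6-(trimethylsilyl)hex-5-ynoate
Product: 20 methyl (S)-4-hydroxy-6-(trimethylsilyl)hex-5-ynoate
Conditions: Ru[(S,S)-TsDPEN](p-cymene) (1 mol%), i-PrOH, rt
Reagents that add atoms: none
Why: Noyori asymmetric transfer hydrogenation, in which the (S,S)-catalyst reduces the ynone to the (S)-propargylic alcohol (future C4) in high ee under neutral conditions that avoid lactonisation.

**Step 12**
Reactants: 20 methyl (S)-4-hydroxy-6-(trimethylsilyl)hex-5-ynoate
Product: 21 methyl (S)-4-(tert-butyldimethylsilyloxy)-6-(trimethylsilyl)hex-5-ynoate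
Conditions: TBSCl, imidazole, DMF, 0 °C → rt (run directly on crude 20)
Reagents that add atoms: tert-butyldimethylsilyl chloride, CC(C)(C)[Si](C)(C)Cl
Why: standard O-silylation protects the γ-hydroxy ester at once, which prevents lactonisation and leaves the configuration unchanged.

**Step 13**
Reactants: 21 methyl (S)-4-(tert-butyldimethylsilyloxy)-6-(trimethylsilyl)hex-5-ynoate
Product: 22 methyl (S)-4-(tert-butyldimethylsilyloxy)hex-5-ynoate
Conditions: K2CO3 (0.2 equiv), MeOH, 0 °C
Reagents that add atoms: none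
Why: base-catalysed methanolysis (protodesilylation) cleaves only the C(sp)–Si bond, leaving the TBS ether and the methyl ester intact.

**Step 14**
Reactants: 22 methyl (S)-4-(tert-butyldimethylsilyloxy)hex-5-ynoate
Product: 23 methyl (S)-4-(tert-butyldimethylsilyloxy)hex-5-enoate
Conditions: H2 (1 atm), Pd/CaCO3 poisoned with Pb(OAc)2 (Lindlar catalyst), quinoline, hexane/EtOAc, rt
Reagents that add atoms: none
Why: Lindlar semi-hydrogenation of the terminal alkyne gives the terminal alkene needed for metathesis without touching the stereocentre.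

**Step 15**
Reactants: 23 methyl (S)-4-(tert-butyldimethylsilyloxy)hex-5-enoate; 24 (E)-crotonaldehyde
Product: 25 methyl (S,E)-4-(tert-butyldimethylsilyloxy)-7-oxohept-5-enoate
Conditions: second-generation Hoveyda–Grubbs catalyst RuCl2(SIMes)(=CH-C6H4-2-O-i-Pr) (5 mol%), crotonaldehyde (5 equiv), CH2Cl2, 40 °C
Reagents that add atoms: none
Why: olefin cross-metathesis with excess crotonaldehyde gives the E-enal under thermodynamic control and releases propene, while the hindered allylic silyl ether does not homodimerise.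

**Step 16**
Reactants: 16 (S)-2-bromo-4-[(2Z,5Z)-octa-2,5-dien-1-yl]-4-(triethylsilyloxy)cyclopent-2-en-1-one; 25 methyl (S,E)-4-(tert-butyldimethylsilyloxy)-7-oxohept-5-enoate
Product: 27 methyl (4S,5E,12S,14Z,17Z)-10-bromo-4-(tert-butyldimethylsilyloxy)-7-hydroxy-9-oxo-12-(triethylsilyloxy)prosta-5,10,14,17-tetraenoate (mixture at C7 and C8), via lithium dienolate 26 (not isolated)
Conditions: LiN(i-Pr)2 (1.05 equiv), THF, −78 °C; then 25, −78 °C; aq. NH4Cl at −78 °C
Reagents that add atoms: none
Why: intermolecular aldol addition in which kinetic deprotonation at the only enolisable position (C8) gives the lithium dienolate that adds 1,2 to the enal and forms the C7–C8 bond; the C7/C8 diastereomers do not matter because both centres become sp2 in step 17.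

**Step 17**
Reactants: 27 methyl (4S,5E,12S,14Z,17Z)-10-bromo-4-(tert-butyldimethylsilyloxy)-7-hydroxy-9-oxo-12-(triethylsilyloxy)prosta-5,10,14,17-tetraenoate
Product: 29 methyl (4S,5E,7Z,12R,14Z,17Z)-10-bromo-4-(tert-butyldimethylsilyloxy)-9-oxo-12-(triethylsilyloxy)prosta-5,7,10,14,17-pentaenoate, via allylic mesylate 28 (not isolated)
Conditions: MsCl, Et3N (excess), CH2Cl2, −20 °C → rt; 7Z isomer separated from 7E by silica chromatography/HPLC
Reagents that add atoms: none
Why: mesylation and E1cB elimination complete the aldol condensation and give the cross-conjugated dienone as a separable mixture of C7 geometric isomers, from which the required 7Z isomer (C6 syn to the C9 carbonyl) is isolated; C4 and C12 are untouched.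

**Step 18**
Reactants: 29 methyl (4S,5E,7Z,12R,14Z,17Z)-10-bromo-4-(tert-butyldimethylsilyloxy)-9-oxo-12-(triethylsilyloxy)prosta-5,7,10,14,17-pentaenoate
Product: 30 methyl (4S,5E,7Z,12R,14Z,17Z)-10-bromo-4,12-dihydroxy-9-oxoprosta-5,7,10,14,17-pentaenoate (CNP0168693.1)
Conditions: HF·pyridine, pyridine, THF, 0 °C → rt
Reagents that add atoms: none
Why: pyridine-buffered fluoride desilylation removes both silyl ethers without acid-induced lactonisation or dehydration and gives the target with all stereochemistry intact.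

**Compound list**
1 | (R)-4-(tert-butyldimethylsilyloxy)cyclopent-2-en-1-one | O=C1C=C[C@H](O[Si](C)(C)C(C)(C)C)C1 | starting material
2 | propargyl bromide (3-bromoprop-1-yne) | C#CCBr | starting material
3 | allenylzinc bromide | C=C=C[Zn]Br | intermediate
4 | (1S,4R)-4-(tert-butyldimethylsilyloxy)-1-(prop-2-yn-1-yl)cyclopent-2-en-1-ol (OH cis to OTBS) | C#CC[C@@]1(O)C=C[C@H](O[Si](C)(C)C(C)(C)C)C1 | intermediate
5 | 1-bromopent-2-yne | CCC#CCBr | starting material
6 | 1-iodopent-2-yne | CCC#CCI | intermediate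
7 | copper acetylide of 4 | [Cu]C#CC[C@@]1(O)C=C[C@H](O[Si](C)(C)C(C)(C)C)C1 | intermediate
8 | (1S,4R)-4-(tert-butyldimethylsilyloxy)-1-(octa-2,5-diyn-1-yl)cyclopent-2-en-1-ol | CCC#CCC#CC[C@@]1(O)C=C[C@H](O[Si](C)(C)C(C)(C)C)C1 | intermediate
9 | (1S,4R)-4-(tert-butyldimethylsilyloxy)-1-[(2Z,5Z)-octa-2,5-dien-1-yl]cyclopent-2-en-1-ol | CC/C=C\C/C=C\C[C@@]1(O)C=C[C@H](O[Si](C)(C)C(C)(C)C)C1 | intermediate
10 | (1S,4R)-1-[(2Z,5Z)-octa-2,5-dien-1-yl]cyclopent-2-ene-1,4-diol | CC/C=C\C/C=C\C[C@@]1(O)C=C[C@H](O)C1 | intermediate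
11 | (S)-4-hydroxy-4-[(2Z,5Z)-octa-2,5-dien-1-yl]cyclopent-2-en-1-one | CC/C=C\C/C=C\C[C@@]1(O)C=CC(=O)C1 | intermediate
12 | (S)-4-[(2Z,5Z)-octa-2,5-dien-1-yl]-4-(triethylsilyloxy)cyclopent-2-en-1-one | CC/C=C\C/C=C\C[C@@]1(O[Si](CC)(CC)CC)C=CC(=O)C1 | intermediate
13 | 2,3-epoxy-4-[(2Z,5Z)-octa-2,5-dien-1-yl]-4-(triethylsilyloxy)cyclopentan-1-one, epoxide trans to OTES | CC/C=C\C/C=C\C[C@@]1(O[Si](CC)(CC)CC)[C@H]2O[C@H]2C(=O)C1 | intermediate
14 | 2-bromo-3-hydroxy-4-[(2Z,5Z)-octa-2,5-dien-1-yl]-4-(triethylsilyloxy)cyclopentan-1-one, Br trans to OH, OH trans to OTES | CC/C=C\C/C=C\C[C@@]1(O[Si](CC)(CC)CC)[C@@H](O)[C@H](Br)C(=O)C1 | intermediate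
15 | 3-O-methanesulfonate of 14 | CC/C=C\C/C=C\C[C@@]1(O[Si](CC)(CC)CC)[C@@H](OS(C)(=O)=O)[C@H](Br)C(=O)C1 | intermediate
16 | (S)-2-bromo-4-[(2Z,5Z)-octa-2,5-dien-1-yl]-4-(triethylsilyloxy)cyclopent-2-en-1-one | CC/C=C\C/C=C\C[C@@]1(O[Si](CC)(CC)CC)C=C(Br)C(=O)C1 | intermediate
17 | methyl 4-chloro-4-oxobutanoate | COC(=O)CCC(Cl)=O | starting material
18 | bis(trimethylsilyl)acetylene | C[Si](C)(C)C#C[Si](C)(C)C | starting material
19 | methyl 4-oxo-6-(trimethylsilyl)hex-5-ynoate | COC(=O)CCC(=O)C#C[Si](C)(C)C | intermediate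
20 | methyl (S)-4-hydroxy-6-(trimethylsilyl)hex-5-ynoate | COC(=O)CC[C@H](O)C#C[Si](C)(C)C | intermediate
21 | methyl (S)-4-(tert-butyldimethylsilyloxy)-6-(trimethylsilyl)hex-5-ynoate | COC(=O)CC[C@H](O[Si](C)(C)C(C)(C)C)C#C[Si](C)(C)C | intermediate
22 | methyl (S)-4-(tert-butyldimethylsilyloxy)hex-5-ynoate | COC(=O)CC[C@H](O[Si](C)(C)C(C)(C)C)C#C | intermediate
23 | methyl (S)-4-(tert-butyldimethylsilyloxy)hex-5-enoate | COC(=O)CC[C@H](O[Si](C)(C)C(C)(C)C)C=C | intermediate
24 | (E)-crotonaldehyde | C/C=C/C=O | starting material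
25 | methyl (S,E)-4-(tert-butyldimethylsilyloxy)-7-oxohept-5-enoate | COC(=O)CC[C@H](O[Si](C)(C)C(C)(C)C)/C=C/C=O | intermediate
26 | lithium dienolate of 16 (O–Li at C9, C8=C9 and C10=C11) | CC/C=C\C/C=C\C[C@@]1(O[Si](CC)(CC)CC)C=C(Br)C(O[Li])=C1 | intermediate
27 | methyl (4S,5E,12S,14Z,17Z)-10-bromo-4-(tert-butyldimethylsilyloxy)-7-hydroxy-9-oxo-12-(triethylsilyloxy)prosta-5,10,14,17-tetraenoate, diastereomer mixture at C7 and C8 | CC/C=C\C/C=C\C[C@@]1(O[Si](CC)(CC)CC)C=C(Br)C(=O)C1C(O)/C=C/[C@@H](O[Si](C)(C)C(C)(C)C)CCC(=O)OC | intermediate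
28 | 7-O-methanesulfonate of 27 | CC/C=C\C/C=C\C[C@@]1(O[Si](CC)(CC)CC)C=C(Br)C(=O)C1C(OS(C)(=O)=O)/C=C/[C@@H](O[Si](C)(C)C(C)(C)C)CCC(=O)OC | intermediate
29 | methyl (4S,5E,7Z,12R,14Z,17Z)-10-bromo-4-(tert-butyldimethylsilyloxy)-9-oxo-12-(triethylsilyloxy)prosta-5,7,10,14,17-pentaenoate | CC/C=C\C/C=C\C[C@@]1(O[Si](CC)(CC)CC)C=C(Br)C(=O)/C1=C\C=C\[C@@H](O[Si](C)(C)C(C)(C)C)CCC(=O)OC | intermediate
30 | methyl (4S,5E,7Z,12R,14Z,17Z)-10-bromo-4,12-dihydroxy-9-oxoprosta-5,7,10,14,17-pentaenoate | CC/C=C\C/C=C\C[C@@]1(O)C=C(Br)C(=O)/C1=C\C=C\[C@@H](O)CCC(=O)OC | target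

**Totals**
Total step count: 18. Longest linear sequence: 12 steps (steps 1–9, then 16–18, from compound 1); the enal branch is 6 steps (10–15) before the coupling.

**Three steps most likely to fail**

Step 17 is the weakest point, because the elimination is not stereoselective at C7=C8 and the 7E isomer may dominate. The fallback sets out from aldol 27 and returns at 29. Acetylate 27 (Ac2O, DMAP, pyridine) to the 7-acetate F4 and eliminate with DBU. Take the resulting 7E dienone F5 and irradiate it (Pyrex-filtered light, benzene, rt) to a photostationary mixture of C7 isomers. Separate 29 from this and recycle F5 together with any C5 isomer, so that the geometry is set by photoisomerisation instead of by the elimination.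

Step 8 may give poor regiocontrol in the bromide opening or lose the triethylsilyl ether. The fallback sets out from enone 12 and returns at 16, bypassing steps 7–9. Treat 12 with Me3SiBr (CH2Cl2, −78 → −40 °C) to give the 3-bromo silyl enol ether F1 by conjugate addition with O-silylation. Brominate this electron-rich enol ether in the same flask with N-bromosuccinimide at −78 °C, which is much faster than attack on the skipped diene, to give the 2,3-dibromocyclopentanone F2. Then add Et3N to eliminate HBr (E1cB) and reach 16.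

Step 16 may suffer from decomposition of the hindered lithium dienolate of the α-bromoenone or from retro-aldol. The fallback sets out from 16 and returns at 27. Convert 16 with Me3SiOTf/Et3N (CH2Cl2, 0 °C) into the 2-(trimethylsilyloxy)cyclopentadiene F3. Join F3 to enal 25 in a Lewis-acid-mediated Mukaiyama aldol addition (BF3·OEt2, CH2Cl2, −78 °C), which after aqueous work-up gives 27.

**Further compounds**
F1 | step 8 | 3-bromo-4-[(2Z,5Z)-octa-2,5-dien-1-yl]-4-(triethylsilyloxy)-1-(trimethylsilyloxy)cyclopent-1-ene (quaternary centre as in 12, mixture at C3) | CC/C=C\C/C=C\C[C@@]1(O[Si](CC)(CC)CC)C(Br)C=C(O[Si](C)(C)C)C1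
F2 | step 8 | 2,3-dibromo-4-[(2Z,5Z)-octa-2,5-dien-1-yl]-4-(triethylsilyloxy)cyclopentan-1-one (quaternary centre as in 12, mixture at C2 and C3) | CC/C=C\C/C=C\C[C@@]1(O[Si](CC)(CC)CC)C(Br)C(Br)C(=O)C1
F3 | step 16 | 3-bromo-5-[(2Z,5Z)-octa-2,5-dien-1-yl]-5-(triethylsilyloxy)-2-(trimethylsilyloxy)cyclopenta-1,3-diene (quaternary centre as in 16) | CC/C=C\C/C=C\C[C@@]1(O[Si](CC)(CC)CC)C=C(Br)C(O[Si](C)(C)C)=C1
F4 | step 17 | 7-O-acetate of 27 (mixture at C7 and C8) | CC/C=C\C/C=C\C[C@@]1(O[Si](CC)(CC)CC)C=C(Br)C(=O)C1C(OC(C)=O)/C=C/[C@@H](O[Si](C)(C)C(C)(C)C)CCC(=O)OC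
F5 | step 17 | methyl (4S,5E,7E,12R,14Z,17Z)-10-bromo-4-(tert-butyldimethylsilyloxy)-9-oxo-12-(triethylsilyloxy)prosta-5,7,10,14,17-pentaenoate | CC/C=C\C/C=C\C[C@@]1(O[Si](CC)(CC)CC)C=C(Br)C(=O)/C1=C/C=C/[C@@H](O[Si](C)(C)C(C)(C)C)CCC(=O)OC
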